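**Strategy.** Everything rests on disconnecting the aryl ether bond O1–C8a of ring C. O1 joins C8a of ring A to the carbinol stereocentre C2, so this bond can be formed while all four bonds at C2 stay untouched; the (S) configuration, set earlier by a boron aldol, passes unchanged into the flavanone. In one operation a palladium-catalysed intramolecular etherification closes ring C as a 4-methylenechroman. The precursor is an (S)-homoallylic alcohol: ring B (phenol benzylated) sits on the carbinol carbon, and a 6-bromo-2,3,4-trimethoxyphenyl ring A sits on a 1,1-disubstituted alkene that masks the base-sensitive C4 ketone. Alkene cleavage and hydrogenolysis then give the target.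

Key step: step 6

Numbering: flavanone numbering is used throughout (O1, C2, C3, C4, C4a, C5–C8, C8a; ring A is the benzo ring, ring C the pyranone ring, ring B the 2-aryl group).

Assumption: the enol borinate made with (+)-Ipc2BCl (from (−)-α-pinene, isopinocampheyl groups (1S,2R,3S,5S)) is taken to attack the Si face of aldehyde 3, the sense usual for methyl ketones, giving the (S)-aldol; if the opposite sense were found, (−)-Ipc2BCl would be used with no other change.

**Step 1**
Reactants: 1 5-bromo-1,2,3-trimethoxybenzene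
Product: 2 1-(6-bromo-2,3,4-trimethoxyphenyl)ethan-1-one
Conditions: AcCl (1.2 equiv), AlCl3 (1.2 equiv), CH2Cl2, −10 → 0 °C; ice/dilute HCl
Reagents that add atoms: acetyl chloride, CC(=O)Cl
Why: Friedel–Crafts acylation: the two free ring positions of 1 are equivalent, each para to one methoxy group and ortho to another, so the acylium ion can only enter between Br and OMe, and low temperature with barely more than one equivalent of AlCl3 should spare the methoxy group next to the new ketone.

**Step 2**
Reactants: 2 1-(6-bromo-2,3,4-trimethoxyphenyl)ethan-1-one; 3 4-benzyloxy-3-methoxybenzaldehyde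
Product: 6 (S)-3-(4-benzyloxy-3-methoxyphenyl)-1-(6-bromo-2,3,4-trimethoxyphenyl)-3-hydroxypropan-1-one, via enol borinate 4 (not isolated), via borinate aldolate 5 (not isolated)
Conditions: (+)-Ipc2BCl (1.4 equiv), Et3N (1.6 equiv), Et2O, 0 °C; then 3, −78 → −20 °C; then pH 7 buffer, MeOH, 30% H2O2, 0 °C
Reagents that add atoms: none
Why: Diisopinocampheylboron aldol reaction of a methyl ketone: Et3N-assisted enolisation gives enol borinate 4, which adds to aldehyde 3 through a cyclic boron-centred transition state in which the isopinocampheyl ligands of the (+)-reagent direct attack to the Si face and so set C2 as (S), and the buffered peroxide work-up frees the aldol from 5 without the base that would cause dehydration or retro-aldol cleavage.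

**Step 3**
Reactants: 6 (S)-3-(4-benzyloxy-3-methoxyphenyl)-1-(6-bromo-2,3,4-trimethoxyphenyl)-3-hydroxypropan-1-one
Product: 7 (S)-3-(4-benzyloxy-3-methoxyphenyl)-1-(6-bromo-2,3,4-trimethoxyphenyl)-3-(tert-butyldimethylsilyloxy)propan-1-one
Conditions: TBSOTf (1.2 equiv), 2,6-lutidine (2 equiv), CH2Cl2, −78 → 0 °C
Reagents that add atoms: tert-butyldimethylsilyl triflate, CC(C)(C)[Si](C)(C)OS(=O)(=O)C(F)(F)F
Why: Silylation of a secondary alcohol with a silyl triflate and a hindered pyridine base, fast at low temperature and leaving the C–O bond at the stereocentre intact, protects the hydroxyl so that the β-hydroxy ketone cannot quench or be cleaved by the methylenation reagent.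

**Step 4**
Reactants: 7 (S)-3-(4-benzyloxy-3-methoxyphenyl)-1-(6-bromo-2,3,4-trimethoxyphenyl)-3-(tert-butyldimethylsilyloxy)propan-1-one
Product: 8 (S)-tert-butyl{[1-(4-benzyloxy-3-methoxyphenyl)-3-(6-bromo-2,3,4-trimethoxyphenyl)but-3-en-1-yl]oxy}dimethylsilane
Conditions: Cp2Ti(CH2)(Cl)AlMe2 (Tebbe reagent, 0.5 M in toluene, 1.5–2 equiv), pyridine (cat.), THF, −40 → 20 °C; 1 M NaOH quench
Reagents that add atoms: Cp2Ti(CH2)(Cl)AlMe2, C[Al-]1(C)C[Ti]([Cl+]1)(C1C=CC=C1)C1C=CC=C1
Why: Tebbe methylenation: the titanium methylidene adds to the carbonyl in a [2+2] fashion and the oxatitanacyclobutane collapses to the 1,1-disubstituted alkene, a non-basic process that tolerates hindered, enolisable ketones, the aryl bromide and the silyl and benzyl ethers, and that stores the C4 ketone in a form inert to the carbonate base of step 6.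

**Step 5**
Reactants: 8 (S)-tert-butyl{[1-(4-benzyloxy-3-methoxyphenyl)-3-(6-bromo-2,3,4-trimethoxyphenyl)but-3-en-1-yl]oxy}dimethylsilane
Product: 9 (S)-1-(4-benzyloxy-3-methoxyphenyl)-3-(6-bromo-2,3,4-trimethoxyphenyl)but-3-en-1-ol
Conditions: TBAF (1.2 equiv), THF, 0 → 20 °C; aqueous work-up
Reagents that add atoms: none
Why: Fluoride-mediated desilylation driven by the strong Si–F bond frees the secondary alcohol without touching the C–O bond at the stereocentre, the alkene or the aryl bromide.

**Step 6**
Reactants: 9 (S)-1-(4-benzyloxy-3-methoxyphenyl)-3-(6-bromo-2,3,4-trimethoxyphenyl)but-3-en-1-ol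
Product: 10 (S)-2-(4-benzyloxy-3-methoxyphenyl)-5,6,7-trimethoxy-4-methylenechroman
Conditions: Pd(OAc)2 (5 mol %), 2-(di-tert-butylphosphino)-1,1'-binaphthyl (6 mol %), Cs2CO3 (1.5 equiv), toluene (0.05 M), 70–80 °C, argon
Reagents that add atoms: none
Why: Pd(OAc)2 is reduced in the flask to zerovalent palladium, which inserts into the C8a–Br bond of ring A; carbonate-assisted exchange of bromide for the C2 alkoxide gives a seven-membered oxapalladacycle, and C–O reductive elimination releases the product and the catalyst. The closest known reaction type is the intramolecular Buchwald–Hartwig etherification of aryl halides with secondary alcohols, which gives chromans. Ring C, six-membered, closes by forming O1–C8a in that reductive elimination, with the exocyclic alkene as a spectator. No stereocentre is created: C2 keeps the (S) configuration from step 2 because none of its four bonds is made or broken. The step needs reductive elimination to outrun β-hydride elimination of the palladium alkoxide (which would oxidise C2 and reduce the C–Br bond) and must not generate a palladium hydride that moves the exocyclic alkene into the ring; the bulky, electron-rich di-tert-butyl biaryl phosphine, the weak base and the favourable six-ring closure should secure this, and the bromide fixes the site on ring A. A Heck reaction is excluded because insertion of the attached alkene would need a three- or four-membered ring.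

**Step 7**
Reactants: 10 (S)-2-(4-benzyloxy-3-methoxyphenyl)-5,6,7-trimethoxy-4-methylenechroman
Product: 12 (S)-2-(4-benzyloxy-3-methoxyphenyl)-5,6,7-trimethoxychroman-4-one, via diol 11 (not isolated)
Conditions: OsO4 (2 mol %), NaIO4 (4 equiv), 2,6-lutidine (2 equiv), 1,4-dioxane/H2O 3:1, 20 °C
Reagents that add atoms: OsO4, O=[Os](=O)(=O)=O (catalytic, delivers the C4 oxygen); NaIO4, [Na+].[O-]I(=O)(=O)=O (terminal oxygen source)
Why: Lemieux–Johnson oxidation: OsO4 dihydroxylates the exocyclic alkene to diol 11, which NaIO4 cleaves to the C4 ketone and formaldehyde while regenerating OsO4, and the near-neutral lutidine-buffered medium should neither epimerise C2 (no base-induced ring opening to the chalcone) nor attack the electron-rich arenes.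

**Step 8**
Reactants: 12 (S)-2-(4-benzyloxy-3-methoxyphenyl)-5,6,7-trimethoxychroman-4-one
Product: 13 agecorynin E, (S)-2-(4-hydroxy-3-methoxyphenyl)-5,6,7-trimethoxychroman-4-one
Conditions: H2 (1 atm), 10% Pd/C, EtOAc, 20 °C
Reagents that add atoms: none
Why: Catalytic hydrogenolysis of the benzyl aryl ether under neutral conditions releases the 4'-phenol; the reaction is stopped at uptake of one equivalent of H2 so that the benzylic C2–O1 bond and the ketone stay intact, and the absence of base avoids racemisation of the 4'-hydroxyflavanone by ring opening.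

**Compound list**
1 | 5-bromo-1,2,3-trimethoxybenzene | COc1cc(Br)cc(OC)c1OC | starting material
2 | 1-(6-bromo-2,3,4-trimethoxyphenyl)ethan-1-one | CC(=O)c1c(Br)cc(OC)c(OC)c1OC | intermediate
3 | 4-benzyloxy-3-methoxybenzaldehyde (O-benzylvanillin) | COc1cc(C=O)ccc1OCc1ccccc1 | starting material
4 | 1-(6-bromo-2,3,4-trimethoxyphenyl)vinyl bis[(1S,2R,3S,5S)-isopinocampheyl]borinate (enol borinate) | C=C(OB([C@H]1C[C@H]2C[C@@H]([C@@H]1C)C2(C)C)[C@H]1C[C@H]2C[C@@H]([C@@H]1C)C2(C)C)c1c(Br)cc(OC)c(OC)c1OC | intermediate
5 | (S)-1-(4-benzyloxy-3-methoxyphenyl)-3-(6-bromo-2,3,4-trimethoxyphenyl)-3-oxopropyl bis[(1S,2R,3S,5S)-isopinocampheyl]borinate (borinate aldolate) | COc1cc([C@@H](OB([C@H]2C[C@H]3C[C@@H]([C@@H]2C)C3(C)C)[C@H]2C[C@H]3C[C@@H]([C@@H]2C)C3(C)C)CC(=O)c2c(Br)cc(OC)c(OC)c2OC)ccc1OCc1ccccc1 | intermediate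
6 | (S)-3-(4-benzyloxy-3-methoxyphenyl)-1-(6-bromo-2,3,4-trimethoxyphenyl)-3-hydroxypropan-1-one | COc1cc([C@@H](O)CC(=O)c2c(Br)cc(OC)c(OC)c2OC)ccc1OCc1ccccc1 | intermediate
7 | (S)-3-(4-benzyloxy-3-methoxyphenyl)-1-(6-bromo-2,3,4-trimethoxyphenyl)-3-(tert-butyldimethylsilyloxy)propan-1-one | COc1cc([C@@H](O[Si](C)(C)C(C)(C)C)CC(=O)c2c(Br)cc(OC)c(OC)c2OC)ccc1OCc1ccccc1 | intermediate
8 | (S)-tert-butyl{[1-(4-benzyloxy-3-methoxyphenyl)-3-(6-bromo-2,3,4-trimethoxyphenyl)but-3-en-1-yl]oxy}dimethylsilane | COc1cc([C@@H](O[Si](C)(C)C(C)(C)C)CC(=C)c2c(Br)cc(OC)c(OC)c2OC)ccc1OCc1ccccc1 | intermediate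
9 | (S)-1-(4-benzyloxy-3-methoxyphenyl)-3-(6-bromo-2,3,4-trimethoxyphenyl)but-3-en-1-ol | COc1cc([C@@H](O)CC(=C)c2c(Br)cc(OC)c(OC)c2OC)ccc1OCc1ccccc1 | intermediate
10 | (S)-2-(4-benzyloxy-3-methoxyphenyl)-5,6,7-trimethoxy-4-methylenechroman | COc1cc([C@@H]2CC(=C)c3c(cc(OC)c(OC)c3OC)O2)ccc1OCc1ccccc1 | intermediate
11 | (2S)-2-(4-benzyloxy-3-methoxyphenyl)-4-(hydroxymethyl)-5,6,7-trimethoxychroman-4-ol (C4 epimers) | COc1cc([C@@H]2CC(O)(CO)c3c(cc(OC)c(OC)c3OC)O2)ccc1OCc1ccccc1 | intermediate
12 | (S)-2-(4-benzyloxy-3-methoxyphenyl)-5,6,7-trimethoxychroman-4-one | COc1cc([C@@H]2CC(=O)c3c(cc(OC)c(OC)c3OC)O2)ccc1OCc1ccccc1 | intermediate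
13 | agecorynin E, (S)-2-(4-hydroxy-3-methoxyphenyl)-5,6,7-trimethoxychroman-4-one | COc1cc([C@@H]2CC(=O)c3c(cc(OC)c(OC)c3OC)O2)ccc1O | target

**Step count.** Total: 8 steps. Longest linear sequence: 8 steps (1 → 13); aldehyde 3 enters at step 2 without steps of its own.

**Steps most likely to fail**

1. Step 6. What may go wrong: β-hydride elimination from the palladium alkoxide, which would remove bromine from ring A and oxidise the carbinol; migration of the exocyclic double bond into ring C by a palladium hydride; or slow C–O reductive elimination from the electron-rich aryl group. Fallback, setting out from 9 and coming back at 10: the ring would be closed in the copper Ullmann manifold, which forms no metal hydride. An aromatic Finkelstein exchange (CuI, NaI, trans-N,N'-dimethylcyclohexane-1,2-diamine, 1,4-dioxane, 110 °C) would turn 9 into (S)-1-(4-benzyloxy-3-methoxyphenyl)-3-(6-iodo-2,3,4-trimethoxyphenyl)but-3-en-1-ol F1. Ullmann etherification of F1 (CuI, 3,4,7,8-tetramethyl-1,10-phenanthroline, Cs2CO3, toluene, 110 °C) should then give 10 with C2 untouched.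

2. Step 2. What may go wrong: weak facial discrimination in the boron aldol transition state (methyl ketone enol borinates are less selective than those of ethyl ketones), sluggish enolisation of the hindered ketone, or competing reduction of the aldehyde by the borane reagent. A modest enantiomeric excess could first be raised by recrystallising 6 or 9. Fallback, setting out from 2 (with 3) and coming back at 6: the C–C bond and the stereocentre would be made separately. Claisen–Schmidt condensation (Ba(OH)2·8H2O, MeOH, 40 °C) should give (E)-3-(4-benzyloxy-3-methoxyphenyl)-1-(6-bromo-2,3,4-trimethoxyphenyl)prop-2-en-1-one F2. Copper-catalysed enantioselective conjugate borylation (CuCl, NaOtBu, a Josiphos-type bisphosphine of the enantiomeric series that leads to the (S)-boronate, B2pin2, MeOH, THF, 20 °C) would give (S)-3-(4-benzyloxy-3-methoxyphenyl)-1-(6-bromo-2,3,4-trimethoxyphenyl)-3-(4,4,5,5-tetramethyl-1,3,2-dioxaborolan-2-yl)propan-1-one F3. Oxidation of the C–B bond with retention (NaBO3·4H2O, THF/H2O, 20 °C) would give 6.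

3. Step 4. What may go wrong: failure of the titanium methylidene to reach the carbonyl flanked by Br and OMe, or enolisation followed by β-elimination of the silyloxy group. Fallback, setting out from 7 and coming back at 8: a Peterson olefination in two stages. Me3SiCH2Li premixed with anhydrous CeCl3 (THF, −78 °C) should add to the hindered ketone without halogen–metal exchange, giving (4S)-4-(4-benzyloxy-3-methoxyphenyl)-2-(6-bromo-2,3,4-trimethoxyphenyl)-4-(tert-butyldimethylsilyloxy)-1-(trimethylsilyl)butan-2-ol F4 (C2 epimers). KH (THF, 0 → 20 °C) would then induce syn-elimination of silanolate to give 8.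

**Further compounds**
F1 | step 6 | (S)-1-(4-benzyloxy-3-methoxyphenyl)-3-(6-iodo-2,3,4-trimethoxyphenyl)but-3-en-1-ol | COc1cc([C@@H](O)CC(=C)c2c(I)cc(OC)c(OC)c2OC)ccc1OCc1ccccc1
F2 | step 2 | (E)-3-(4-benzyloxy-3-methoxyphenyl)-1-(6-bromo-2,3,4-trimethoxyphenyl)prop-2-en-1-one | COc1cc(/C=C/C(=O)c2c(Br)cc(OC)c(OC)c2OC)ccc1OCc1ccccc1
F3 | step 2 | (S)-3-(4-benzyloxy-3-methoxyphenyl)-1-(6-bromo-2,3,4-trimethoxyphenyl)-3-(4,4,5,5-tetramethyl-1,3,2-dioxaborolan-2-yl)propan-1-one | COc1cc([C@@H](B2OC(C)(C)C(C)(C)O2)CC(=O)c2c(Br)cc(OC)c(OC)c2OC)ccc1OCc1ccccc1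
F4 | step 4 | (4S)-4-(4-benzyloxy-3-methoxyphenyl)-2-(6-bromo-2,3,4-trimethoxyphenyl)-4-(tert-butyldimethylsilyloxy)-1-(trimethylsilyl)butan-2-ol (C2 epimers) | COc1cc([C@@H](O[Si](C)(C)C(C)(C)C)CC(O)(C[Si](C)(C)C)c2c(Br)cc(OC)c(OC)c2OC)ccc1OCc1ccccc1
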